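The runs are simulated on assumed constants; noise was put on by code.

The vessel is closed, stirred and isothermal, and its charge of [substrate] = 1.5 M lies between the dusk and autumn charges.

| setting | dusk | autumn | flask |
|---|---|---|---|
| substrate | 1 M | 2.2 M | 1.5 M |
| remark | run made earlier | run made earlier |  |
| time |  |  | 30 h |

- dusk (time / h: intermediate A / %, target / %): 0.333: 54.4, 12.2; 0.833: 46.4, 14.5; 2.50: 32.0, 15.2; 6.00: 30.3, 15.4; 15.0: 29.9, 16.0; 40.0: 29.8, 15.9
- autumn (time / h: intermediate A / %, target / %): 0.333: 54.1, 12.4; 0.833: 46.6, 14.4; 2.50: 32.2, 15.2; 6.00: 29.4, 15.2; 15.0: 30.0, 15.8; 40.0: 30.7, 15.8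

(standard deviation of a reading: 0.3 percentage points)

- the moment within 30 h at which there is most intermediate A
- the amount of intermediate A, in percent of the substrate charged, at that time

- the earlier runs were read with a standard deviation of 0.3 percentage points

The two earlier runs read alike in percent, 54.4% against 54.1% at 0.333 h, so I draw the asked flask's curve from the dusk run. Follow one substrate molecule: I take it to end either as target or down the intermediate A branch. Target levels off at 15.9% in the dusk run, which gives 5.29 of intermediate A made per target made, the selectivity factor S.

Now the curve, in shares of the charge. In the dusk run intermediate A rises from zero at a mean slope of 1.63 h⁻¹ up to the first reading. Between the first two dusk readings, S turns target's gain into 12.2% of intermediate A made, yet the reading fell, so 20.2% went onward. Per hour and per amount standing, I reckon that as a net loss constant of 0.800 h⁻¹.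

The top is the crossing where making, S times target's slope, equals using, that constant times roughly the first reading. In the dusk run target's slope drops from 0.366 h⁻¹ up to the first reading to 0.0460 h⁻¹ between the first two readings, decaying at 4.98 h⁻¹. The crossing needs 0.0823 h⁻¹, so I put the top at 0.466 h, past the first reading, with a height I expect above 54.4%. After it the dusk readings pass 32.0% at 2.50 h, bend by 6.00 h and run into a level read near 29.8%, lower than the first reading.

The forecast gives 0.32 h and 56%, earlier than my time, and says “The peak is unobserved, since it lies at or before the first sample”.

The flask gives 0.373 h and 54.7%, so my crossing came 0.0930 h late.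

    substrate → intermediate A (k = 0.00140 s⁻¹)
    intermediate A ⇌ intermediate B (K = 0.650, k = 2.80 × 10⁻⁴ s⁻¹)
    substrate → target (k = 2.60 × 10⁻⁴ s⁻¹)
    substrate ⇌ dormant form (K = 0.800, k = 2.80 × 10⁻⁴ s⁻¹)
    intermediate B ⇌ intermediate C (K = 1.80, k = 0.00320 s⁻¹)

At 0.373 h the asked flask holds 12.7% target, and S turns that into 67.2% sent down the branch, beside 68.4% standing as intermediates A, B and C. The neighbour charged with 0.90 M of substrate reaches a top of 54.7%. At 30.0 h it holds 15.7% target, for which S gives 83.1%, and it holds 29.9% intermediate A, 19.4% intermediate B and 35.0% intermediate C, together 84.3%.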